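**Retrosynthetic overview**
- The plan rests on the benzene ring of the target: oxygen on C1 and C3, hydrogen on C2, C4 and C6, and the chain CH2–CH(OAc)–C11H23 on C5, with the only stereocenter outside the ring.
- The ring is cut at C1–C2 and C3–C4 (and reclosed at C1–C6) into a 3-alkylcyclobutenone (C1, C4, C5, C6 and the chain) and ethoxyethyne (C2, C3).
- The cyclobutenone comes from a silyl-protected (R)-homopropargylic alcohol by dichloroketene [2+2] and zinc dechlorination; the alkynol from (R)-2-undecyloxirane and lithium acetylide; the epoxide from 1-tridecene by epoxidation and hydrolytic kinetic resolution.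
- Ring order: oxirane (opened), cyclobutenone (consumed), then the benzene ring, the only ring of the target, in step 7.
- After the ring is made: desilylation, de-ethylation, peracetylation, and selective removal of the two aryl acetates.

Key step: step 7

Remark: the (R,R)-salen cobalt catalyst is taken to be the enantiomer that hydrolyses (S)-2-alkyloxiranes and leaves the (R)-epoxide; the sense should be confirmed on 3 (chiral GC) or 5 (Mosher ester) before material is carried on.

**Step 1**
Reactants: 1 tridec-1-ene
Product: 2 rac-2-undecyloxirane
Conditions: mCPBA, CH2Cl2, 0 °C to rt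
Reagents that add atoms: mCPBA, OOC(=O)c1cccc(Cl)c1
Why: Prilezhaev epoxidation of an unhindered terminal alkene by a peracid is general; the new stereocenter is formed racemic and is resolved in step 2.

**Step 2**
Reactants: 2 rac-2-undecyloxirane
Product: 3 (R)-2-undecyloxirane
Conditions: (R,R)-(salen)Co(OAc) (0.5 mol %; trivalent cobalt, salen = N,N'-bis(3,5-di-tert-butylsalicylidene)-1,2-cyclohexanediamine dianion), H2O (0.55 equiv), minimal THF, 0 °C to rt; distillation from the diol
Reagents that add atoms: none
Why: In the Jacobsen hydrolytic kinetic resolution the chiral cobalt–salen catalyst opens the (S)-epoxide with water far faster than the (R)-epoxide, so the configuration of 3 is set by catalyst control and the unreacted (R)-epoxide should be recovered in high enantiomeric purity.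

**Step 3**
Reactants: 3 (R)-2-undecyloxirane, 4 lithium acetylide ethylenediamine complex
Product: 5 (R)-pentadec-1-yn-4-ol
Conditions: DMSO, 0 °C to rt; then H2O
Reagents that add atoms: none
Why: SN2 opening of a terminal epoxide by an acetylide occurs at the unsubstituted carbon, so the stereocenter is not a reacting atom and keeps its configuration (the descriptor stays R because the propargyl carbon outranks the undecyl chain).

**Step 4**
Reactants: 5 (R)-pentadec-1-yn-4-ol
Product: 6 (R)-tert-butyldimethyl(pentadec-1-yn-4-yloxy)silane
Conditions: TBSCl, imidazole, DMF, rt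
Reagents that add atoms: tert-butyldimethylsilyl chloride, CC(C)(C)[Si](C)(C)Cl
Why: Standard imidazole-promoted silylation of a secondary alcohol masks the hydroxyl, which would otherwise be acylated in step 5 and would trap the ketene intermediates of step 7 as a lactone.

**Step 5**
Reactants: 6 (R)-tert-butyldimethyl(pentadec-1-yn-4-yloxy)silane, 7 trichloroacetyl chloride
Product: 8 (R)-3-[2-(tert-butyldimethylsilyloxy)tridecyl]-4,4-dichlorocyclobut-2-en-1-one
Conditions: Zn–Cu couple, Et2O/DME, rt, slow addition of 7
Reagents that add atoms: none
Why: Dichloroketene, made in the flask by zinc dechlorination of 7, undergoes [2+2] cycloaddition with the terminal alkyne so that the ketene carbonyl carbon bonds to the unsubstituted alkyne carbon, giving the 3-alkyl-4,4-dichlorocyclobutenone, while DME ties up ZnCl2 and spares the silyl ether.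

**Step 6**
Reactants: 8 (R)-3-[2-(tert-butyldimethylsilyloxy)tridecyl]-4,4-dichlorocyclobut-2-en-1-one
Product: 9 (R)-3-[2-(tert-butyldimethylsilyloxy)tridecyl]cyclobut-2-en-1-one
Conditions: Zn dust, AcOH, TMEDA, EtOH, 0 °C to rt
Reagents that add atoms: none
Why: Zinc reduction of the α-chloro ketone C–Cl bonds (zinc enolates protonated by TMEDA-buffered acetic acid) removes both chlorines without reducing the enone, as is established for 3-alkyl-4,4-dichlorocyclobutenones, and any 2,4-dichloro isomer formed by chlorine shift converges on the same product.

**Step 7**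
Reactants: 9 (R)-3-[2-(tert-butyldimethylsilyloxy)tridecyl]cyclobut-2-en-1-one, 10 ethoxyethyne
Product: 15 (R)-3-ethoxy-5-[2-(tert-butyldimethylsilyloxy)tridecyl]phenol, via vinylketene 11 (not isolated), via alkenylcyclobutenone 12 (not isolated), via dienylketene 13 (not isolated), via cyclohexadienone 14 (not isolated)
Conditions: 10 (3 equiv, commercial hexanes solution), PhMe (0.1 M), 80 °C, sealed tube
Reagents that add atoms: none
Why: Heating 9 opens the four-membered ring by 4π electrocyclic cleavage of its C1–C4 bond to vinylketene 11, whose ketene C=C adds ethoxyethyne in a [2+2] cycloaddition to give cyclobutenone 12; a second 4π opening gives dienylketene 13, which closes by 6π electrocyclization to cyclohexadienone 14 and tautomerizes to phenol 15. The closest known reaction type is the Danheiser benzannulation of 3-alkylcyclobutenones with alkoxyalkynes, which gives 5-alkylresorcinol monoalkyl ethers under the same neutral thermal conditions. The one ring closed is the six-membered carbocycle: its C1–C2 and C3–C4 bonds (arene numbering, C1 = C–OH) come from the intermolecular [2+2], and the ring is shut at C1–C6 by thermal disrotatory 6π electrocyclization of the dienylketene that has the ketene and vinyl groups cis on its central double bond. No stereocenter is created, and the existing carbinol center lies outside the reacting array and has no epimerization path under neutral conditions. The selectivity required is the regiochemistry of the ketene–alkyne [2+2]; the polarized ynol ether secures it because its unsubstituted, nucleophilic carbon bonds to the electrophilic ketene carbonyl carbon, which places OEt meta to OH and the chain at C5, while the silyl ether keeps the side-chain oxygen from adding to the ketenes.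

**Step 8**
Reactants: 15 (R)-3-ethoxy-5-[2-(tert-butyldimethylsilyloxy)tridecyl]phenol
Product: 16 (R)-3-ethoxy-5-(2-hydroxytridecyl)phenol
Conditions: HF·pyridine, pyridine, THF, 0 °C to rt
Reagents that add atoms: none
Why: Fluoride-driven cleavage of the silyl ether (Si–F bond formation) leaves the phenol and the aryl ethyl ether untouched, and is done here because a silyl ether could be converted into an alkyl bromide by BBr3 in the next step.

**Step 9**
Reactants: 16 (R)-3-ethoxy-5-(2-hydroxytridecyl)phenol
Product: 17 (R)-5-(2-hydroxytridecyl)benzene-1,3-diol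
Conditions: BBr3 (4 equiv), CH2Cl2, −78 °C to rt; then H2O, NaHCO3
Reagents that add atoms: none
Why: In this Lewis acid dealkylation of an aryl alkyl ether, BBr3 coordinates the ether oxygen and bromide attacks the ethyl carbon, while the phenol and the secondary alcohol are held as borate esters that aqueous work-up hydrolyses with the C–O bond of the stereocenter intact.

**Step 10**
Reactants: 17 (R)-5-(2-hydroxytridecyl)benzene-1,3-diol
Product: 18 (R)-5-(2-acetoxytridecyl)-1,3-phenylene diacetate
Conditions: Ac2O, pyridine, DMAP (cat.), CH2Cl2, rt
Reagents that add atoms: acetic anhydride, CC(=O)OC(C)=O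
Why: DMAP-catalysed acylation with acetic anhydride esterifies all three hydroxyls at oxygen, so the stereocenter is retained.

**Step 11**
Reactants: 18 (R)-5-(2-acetoxytridecyl)-1,3-phenylene diacetate
Product: 19 (R)-1-(3,5-dihydroxyphenyl)tridecan-2-yl acetate
Conditions: pyrrolidine (2.2 equiv), THF, 0 °C; dilute citric acid work-up
Reagents that add atoms: none
Why: In this chemoselective aminolysis the aryl acetates, with their phenoxide leaving groups, react with a secondary amine far faster than the secondary alkyl acetate, so two equivalents at 0 °C should free both phenols and leave the C2 acetate in place.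

**Compound list**
1 | tridec-1-ene | C=CCCCCCCCCCCC | starting material
2 | rac-2-undecyloxirane | CCCCCCCCCCCC1CO1 | intermediate
3 | (R)-2-undecyloxirane | CCCCCCCCCCC[C@@H]1CO1 | intermediate
4 | lithium acetylide ethylenediamine complex | [Li]C#C.NCCN | starting material
5 | (R)-pentadec-1-yn-4-ol | CCCCCCCCCCC[C@H](CC#C)O | intermediate
6 | (R)-tert-butyldimethyl(pentadec-1-yn-4-yloxy)silane | CCCCCCCCCCC[C@H](CC#C)O[Si](C)(C)C(C)(C)C | intermediate
7 | trichloroacetyl chloride | ClC(=O)C(Cl)(Cl)Cl | starting material
8 | (R)-3-[2-(tert-butyldimethylsilyloxy)tridecyl]-4,4-dichlorocyclobut-2-en-1-one | CCCCCCCCCCC[C@H](CC1=CC(=O)C1(Cl)Cl)O[Si](C)(C)C(C)(C)C | intermediate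
9 | (R)-3-[2-(tert-butyldimethylsilyloxy)tridecyl]cyclobut-2-en-1-one | CCCCCCCCCCC[C@H](CC1=CC(=O)C1)O[Si](C)(C)C(C)(C)C | intermediate
10 | ethoxyethyne | CCOC#C | starting material
11 | (5R)-5-(tert-butyldimethylsilyloxy)-3-methylidenehexadec-1-en-1-one (vinylketene, not isolated) | CCCCCCCCCCC[C@H](CC(=C)C=C=O)O[Si](C)(C)C(C)(C)C | intermediate
12 | 4-[(4R)-4-(tert-butyldimethylsilyloxy)pentadec-1-en-2-yl]-3-ethoxycyclobut-2-en-1-one (either configuration at ring C4, not isolated) | CCCCCCCCCCC[C@H](CC(=C)C1C(=O)C=C1OCC)O[Si](C)(C)C(C)(C)C | intermediate
13 | (7R)-7-(tert-butyldimethylsilyloxy)-3-ethoxy-5-methylideneoctadeca-1,3-dien-1-one, ketene and vinyl groups cis on C3=C4 (dienylketene, not isolated) | CCCCCCCCCCC[C@H](CC(=C)/C=C(OCC)\C=C=O)O[Si](C)(C)C(C)(C)C | intermediate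
14 | (R)-5-[2-(tert-butyldimethylsilyloxy)tridecyl]-3-ethoxycyclohexa-2,4-dien-1-one (not isolated) | CCCCCCCCCCC[C@H](CC1=CC(OCC)=CC(=O)C1)O[Si](C)(C)C(C)(C)C | intermediate
15 | (R)-3-ethoxy-5-[2-(tert-butyldimethylsilyloxy)tridecyl]phenol | CCCCCCCCCCC[C@H](Cc1cc(O)cc(OCC)c1)O[Si](C)(C)C(C)(C)C | intermediate
16 | (R)-3-ethoxy-5-(2-hydroxytridecyl)phenol | CCCCCCCCCCC[C@H](Cc1cc(O)cc(OCC)c1)O | intermediate
17 | (R)-5-(2-hydroxytridecyl)benzene-1,3-diol | CCCCCCCCCCC[C@H](Cc1cc(O)cc(O)c1)O | intermediate
18 | (R)-5-(2-acetoxytridecyl)-1,3-phenylene diacetate | CCCCCCCCCCC[C@H](Cc1cc(OC(C)=O)cc(OC(C)=O)c1)OC(C)=O | intermediate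
19 | (R)-1-(3,5-dihydroxyphenyl)tridecan-2-yl acetate | CCCCCCCCCCC[C@H](Cc1cc(O)cc(O)c1)OC(C)=O | target

**Step count and risks**
Total step count: 11. Longest linear sequence: 11 steps (from 1).

Steps most likely to fail:

1. Step 7 (benzannulation). The vinylketene may be drained by dimerization or by acylating the phenol as it forms. Ethoxyethyne may escape to the headspace or fragment to ketene and ethylene if the bath runs much above 80 °C. The second ring opening may stall at the alkenylcyclobutenone. Excess alkyne, moderate dilution and a brief K2CO3/MeOH treatment of the crude (to return any aryl ester to the phenol) are the first countermeasures. Fallback: the arene is bought instead of built. Setting out from epoxide 3, 1,3-bis(benzyloxy)-5-bromobenzene is converted with magnesium in THF into 3,5-bis(benzyloxy)phenylmagnesium bromide F1. F1 opens 3 at its unsubstituted carbon under CuI catalysis (10 mol %, THF, −30 °C) to give (R)-1-[3,5-bis(benzyloxy)phenyl]tridecan-2-ol F2 with the stereocenter untouched. Hydrogenolysis (H2, Pd/C, EtOAc) removes both benzyl groups and the sequence comes back to the route at triol 17.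

2. Step 5 (dichloroketene cycloaddition). The cycloaddition may be slow relative to self-condensation of dichloroketene, and ZnCl2 may strip the silyl group or promote chlorine migration and decomposition of the strained product. Fallback: a keteniminium [2+2] that needs neither zinc nor a dechlorination. Setting out from alkyne 6, N,N-dimethylacetamide is treated with Tf2O and 2,4,6-collidine in 1,2-dichloroethane to give N,N-dimethylketeniminium trifluoromethanesulfonate F3. F3 adds to the terminal alkyne at reflux to give (R)-N-{3-[2-(tert-butyldimethylsilyloxy)tridecyl]cyclobut-2-en-1-ylidene}-N-methylmethanaminium trifluoromethanesulfonate F4. Hydrolysis with aqueous NaHCO3 comes back to the route at cyclobutenone 9, bypassing steps 5 and 6.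

3. Step 9 (de-ethylation). The secondary borate may be displaced by bromide during the long exposure needed to cleave the ethyl ether, with loss or inversion of the stereocenter, or the dealkylation may stop short. Fallback: cap the carbinol as its final ester first and dealkylate with a thiol as nucleophile instead of bromide. Setting out from diol 16, acetylation (Ac2O, pyridine, DMAP) gives (R)-1-(3-acetoxy-5-ethoxyphenyl)tridecan-2-yl acetate F5. AlCl3/EtSH in CH2Cl2 at 0 °C (hard acid on the ether oxygen, thiol attack at the ethyl carbon) should give (R)-1-(3-acetoxy-5-hydroxyphenyl)tridecan-2-yl acetate F6. The remaining phenolic acetate is removed with pyrrolidine as in step 11, and the sequence comes back to the route at target 19, so steps 9 and 10 are not needed.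

**Further compounds**
F1 | step 7 | 3,5-bis(benzyloxy)phenylmagnesium bromide | Br[Mg]c1cc(OCc2ccccc2)cc(OCc2ccccc2)c1
F2 | step 7 | (R)-1-[3,5-bis(benzyloxy)phenyl]tridecan-2-ol | CCCCCCCCCCC[C@H](Cc1cc(OCc2ccccc2)cc(OCc2ccccc2)c1)O
F3 | step 5 | N,N-dimethylketeniminium trifluoromethanesulfonate | C=C=[N+](C)C.[O-]S(=O)(=O)C(F)(F)F
F4 | step 5 | (R)-N-{3-[2-(tert-butyldimethylsilyloxy)tridecyl]cyclobut-2-en-1-ylidene}-N-methylmethanaminium trifluoromethanesulfonate | CCCCCCCCCCC[C@H](CC1=CC(=[N+](C)C)C1)O[Si](C)(C)C(C)(C)C.[O-]S(=O)(=O)C(F)(F)F
F5 | step 9 | (R)-1-(3-acetoxy-5-ethoxyphenyl)tridecan-2-yl acetate | CCCCCCCCCCC[C@H](Cc1cc(OC(C)=O)cc(OCC)c1)OC(C)=O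
F6 | step 9 | (R)-1-(3-acetoxy-5-hydroxyphenyl)tridecan-2-yl acetate | CCCCCCCCCCC[C@H](Cc1cc(O)cc(OC(C)=O)c1)OC(C)=O
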